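Ring B, the central benzene (C1 isobutyryl, C2/C4/C6 hydroxyl, C3/C5 methylene bridges), has its acyl carbon C1 next to the hydroxyl carbon C2. This ortho acyl/hydroxyl pair is made in one operation: the C1–C2 aryne of ring B is generated from a pentasubstituted 2-silylaryl triflate and inserts into the O–C(acyl) bond of isobutyric acid. That forms the C2–O and C1–C(acyl) bonds and completes the hexasubstituted ring. The precursor carries silicon on C1, triflate on C2, methoxymethyl arms on C3 and C5 and MOM ethers on C4 and C6. Acid then unmasks the phenols and the arms, which capture two ring A units (isobutyrylfilicinic acid).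

Key step: step 8

Remark: the target is taken as the structure of the given SMILES; it has no stereocentre, and the enol tautomers of the two rings A interconvert.
Remark: counted from the triflate carbon, the aryne precursor carries the methoxymethyl arms at positions 2 and 4 and the methoxymethoxy groups at 3 and 5; only this assignment maps onto the 1,3,5-oxygen pattern of ring B.

Step 1
Reactants: 1 phloroglucinol (benzene-1,3,5-triol)
Product: 2 2,4,6-tribromobenzene-1,3,5-triol
Conditions: Br2 (3.0 equiv), H2O, 0 °C to rt
Reagents that add atoms: bromine, BrBr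
Why: Electrophilic aromatic bromination of the triply activated ring fills all three free positions, so no regiochemical choice arises and the bromines mark the two arm sites and the future silyl site.

Step 2
Reactants: 2 2,4,6-tribromobenzene-1,3,5-triol
Product: 3 1,3,5-tribromo-2,4,6-tris(methoxymethoxy)benzene
Conditions: NaH (3.3 equiv), MOMCl (3.5 equiv), THF–DMF, 0 °C to rt
Reagents that add atoms: chloromethyl methyl ether, COCCl
Why: Williamson O-alkylation of the acidic phenoxides by the α-chloro ether, in which C-alkylation cannot compete because every ring carbon is substituted, gives base-stable, lithium-chelating acetals.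

Step 3
Reactants: 3 1,3,5-tribromo-2,4,6-tris(methoxymethoxy)benzene
Product: 4 1,3-dibromo-5-(methoxymethyl)-2,4,6-tris(methoxymethoxy)benzene
Conditions: n-BuLi (1.0 equiv), THF, −78 °C; MOMCl (1.2 equiv), −78 to 0 °C
Reagents that add atoms: chloromethyl methyl ether, COCCl
Why: Bromine–lithium exchange gives an aryllithium chelated by two flanking acetal oxygens, which the α-chloro ether alkylates (SN2) to the benzylic methyl ether at the final oxidation level, and the three bromines are equivalent so one equivalent of n-BuLi defines the product.

Step 4
Reactants: 4 1,3-dibromo-5-(methoxymethyl)-2,4,6-tris(methoxymethoxy)benzene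
Product: 5 1-bromo-3,5-bis(methoxymethyl)-2,4,6-tris(methoxymethoxy)benzene
Conditions: n-BuLi (1.0 equiv), THF, −78 °C; MOMCl (1.2 equiv), −78 to 0 °C
Reagents that add atoms: chloromethyl methyl ether, COCCl
Why: A second bromine–lithium exchange and SN2 alkylation at one of two equivalent bromines should work because exchange at −78 °C is far faster than deprotonation of the benzylic ether already present.

Step 5
Reactants: 5 1-bromo-3,5-bis(methoxymethyl)-2,4,6-tris(methoxymethoxy)benzene
Product: 6 2-bromo-4,6-bis(methoxymethyl)benzene-1,3,5-triol
Conditions: HCl (1 M), MeOH, 40 °C; NaHCO3 work-up, used crude at once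
Reagents that add atoms: none
Why: Acid-catalysed acetal methanolysis frees the three phenols, while methanol as solvent returns any benzylic cation from an arm to the methyl ether and the fully substituted ring offers no free carbon for self-condensation.

Step 6
Reactants: 6 2-bromo-4,6-bis(methoxymethyl)benzene-1,3,5-triol
Product: 9 3,5-dihydroxy-2,4-bis(methoxymethyl)-6-(trimethylsilyl)phenyl trifluoromethanesulfonate, via tris(trimethylsilyl) ether 7 (not isolated), via silylated aryl triflate 8 (not isolated)
Conditions: HMDS, THF, 60 °C, evaporate; n-BuLi (1.05 equiv), THF, −78 °C; Tf2O (1.2 equiv), −78 °C; then MeOH, citric acid (cat.), rt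
Reagents that add atoms: hexamethyldisilazane, C[Si](C)(C)N[Si](C)(C)C; trifluoromethanesulfonic anhydride, O=S(=O)(OS(=O)(=O)C(F)(F)F)C(F)(F)F
Why: Bromine–lithium exchange on the per-silylated bromide puts the carbanion on C1 between two equivalent silyloxy groups, a retro-Brook 1,3 O-to-C silyl shift moves one silyl group to C1 and frees the C2 phenoxide for triflation, so the symmetric ring is desymmetrised with no selectivity demand, and the two remaining labile aryl silyl ethers are cleaved by methanol.

Step 7
Reactants: 9 3,5-dihydroxy-2,4-bis(methoxymethyl)-6-(trimethylsilyl)phenyl trifluoromethanesulfonate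
Product: 10 3,5-bis(methoxymethoxy)-2,4-bis(methoxymethyl)-6-(trimethylsilyl)phenyl trifluoromethanesulfonate
Conditions: MOMCl (3 equiv), i-Pr2NEt (4 equiv), CH2Cl2, 0 °C to rt
Reagents that add atoms: chloromethyl methyl ether, COCCl
Why: O-Alkylation of the two phenols under amine base, which does not trigger the silyl triflate, installs fluoride-stable acetals, the one on C6 being the σ-withdrawing group that later steers the aryne.

Step 8
Reactants: 10 3,5-bis(methoxymethoxy)-2,4-bis(methoxymethyl)-6-(trimethylsilyl)phenyl trifluoromethanesulfonate; 11 isobutyric acid (1.2 equiv)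
Product: 12 1-[2-hydroxy-4,6-bis(methoxymethoxy)-3,5-bis(methoxymethyl)phenyl]-2-methylpropan-1-one
Conditions: CsF (4 equiv), THF, 125 °C, sealed tube
Reagents that add atoms: none
Why: Fluoride attacks silicon on C1 and the aryl anion expels triflate from C2 to give the C1–C2 aryne of ring B; isobutyrate (the acid deprotonated by CsF) adds through oxygen at C2, and the carbanion left on C1 attacks the adjacent ester carbonyl, so the acyl group shifts from oxygen to carbon through a four-membered tetrahedral intermediate and the C2 phenoxide is released. The closest known reaction type is the insertion of arynes from 2-silylaryl triflates into the O–C(acyl) bond of carboxylic acids, which gives ortho-hydroxyaryl ketones at elevated temperature in THF. No ring is closed and no stereocentre is formed. The step needs addition at C2, which the σ-withdrawing acetal oxygen on C6 secures by stabilising negative charge on C1 and distorting the aryne so that C2 is the more electrophilic terminus, as in 3-alkoxyarynes; the C3 arm opposes this sterically. It also needs acyl transfer to outrun protonation of the C1 anion, which the high temperature, the binding of the acid proton as CsHF2 and the proximity of the ester carbonyl favour. The acetals and benzylic methyl ethers are inert to CsF.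

Step 9
Reactants: 13 isobutyrylphloroglucinol (2-methyl-1-(2,4,6-trihydroxyphenyl)propan-1-one)
Product: 14 3,5-dihydroxy-6,6-dimethyl-2-(2-methylpropanoyl)cyclohexa-2,4-dien-1-one (isobutyrylfilicinic acid, the ring A acid)
Conditions: NaOMe (3.5 equiv), MeI (2.5 equiv), MeOH, 0 °C to rt
Reagents that add atoms: iodomethane, CI
Why: C-Alkylation of the phloroglucinol enolate by MeI in methanol, the second methyl entering at the carbon already methylated, dearomatises the ring to the gem-dimethyl β-triketone and leaves one nucleophilic enol CH (C4).

Step 10
Reactants: 12 1-[2-hydroxy-4,6-bis(methoxymethoxy)-3,5-bis(methoxymethyl)phenyl]-2-methylpropan-1-one; 14 isobutyrylfilicinic acid (2.2 equiv)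
Product: 16 onind, via triol ketone 15 (not isolated)
Conditions: HCl (1 M), MeOH, 40 °C; evaporate; then 14 (2.2 equiv), TsOH·H2O (0.1 equiv), MeCN, 50 °C
Reagents that add atoms: none
Why: Acetal methanolysis frees the C4 and C6 phenols and, once dimethoxymethane (a formaldehyde equivalent that would otherwise alkylate 14) has been evaporated, acid ionises each ortho/para-hydroxybenzyl methyl ether to an ortho-quinone methide that undergoes Michael addition of the enol carbon C4 of 14, forming both methylene bridges.

Compound list
1 | phloroglucinol (benzene-1,3,5-triol) | Oc1cc(O)cc(O)c1 | starting material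
2 | 2,4,6-tribromobenzene-1,3,5-triol | Oc1c(Br)c(O)c(Br)c(O)c1Br | intermediate
3 | 1,3,5-tribromo-2,4,6-tris(methoxymethoxy)benzene | COCOc1c(Br)c(OCOC)c(Br)c(OCOC)c1Br | intermediate
4 | 1,3-dibromo-5-(methoxymethyl)-2,4,6-tris(methoxymethoxy)benzene | COCc1c(OCOC)c(Br)c(OCOC)c(Br)c1OCOC | intermediate
5 | 1-bromo-3,5-bis(methoxymethyl)-2,4,6-tris(methoxymethoxy)benzene | COCc1c(OCOC)c(COC)c(OCOC)c(Br)c1OCOC | intermediate
6 | 2-bromo-4,6-bis(methoxymethyl)benzene-1,3,5-triol | COCc1c(O)c(COC)c(O)c(Br)c1O | intermediate
7 | 2-bromo-4,6-bis(methoxymethyl)-1,3,5-tris(trimethylsilyloxy)benzene | COCc1c(O[Si](C)(C)C)c(COC)c(O[Si](C)(C)C)c(Br)c1O[Si](C)(C)C | intermediate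
8 | 2,4-bis(methoxymethyl)-6-(trimethylsilyl)-3,5-bis(trimethylsilyloxy)phenyl trifluoromethanesulfonate | COCc1c(O[Si](C)(C)C)c(COC)c(OS(=O)(=O)C(F)(F)F)c([Si](C)(C)C)c1O[Si](C)(C)C | intermediate
9 | 3,5-dihydroxy-2,4-bis(methoxymethyl)-6-(trimethylsilyl)phenyl trifluoromethanesulfonate | COCc1c(O)c(COC)c(OS(=O)(=O)C(F)(F)F)c([Si](C)(C)C)c1O | intermediate
10 | 3,5-bis(methoxymethoxy)-2,4-bis(methoxymethyl)-6-(trimethylsilyl)phenyl trifluoromethanesulfonate (ring B: C1 silyl, C2 triflate) | COCc1c(OCOC)c(COC)c(OS(=O)(=O)C(F)(F)F)c([Si](C)(C)C)c1OCOC | intermediate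
11 | isobutyric acid | CC(C)C(O)=O | starting material
12 | 1-[2-hydroxy-4,6-bis(methoxymethoxy)-3,5-bis(methoxymethyl)phenyl]-2-methylpropan-1-one | CC(C)C(=O)c1c(O)c(COC)c(OCOC)c(COC)c1OCOC | intermediate
13 | isobutyrylphloroglucinol (2-methyl-1-(2,4,6-trihydroxyphenyl)propan-1-one) | CC(C)C(=O)c1c(O)cc(O)cc1O | starting material
14 | 3,5-dihydroxy-6,6-dimethyl-2-(2-methylpropanoyl)cyclohexa-2,4-dien-1-one | CC(C)C(=O)C1=C(O)C=C(O)C(C)(C)C1=O | intermediate
15 | 1-[2,4,6-trihydroxy-3,5-bis(methoxymethyl)phenyl]-2-methylpropan-1-one | CC(C)C(=O)c1c(O)c(COC)c(O)c(COC)c1O | intermediate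
16 | onind, 4,4'-{[2,4,6-trihydroxy-5-(2-methylpropanoyl)-1,3-phenylene]bis(methylene)}bis[3,5-dihydroxy-6,6-dimethyl-2-(2-methylpropanoyl)cyclohexa-2,4-dien-1-one] | CC(C)C(=O)C1=C(O)C(Cc2c(O)c(CC3=C(O)C(C)(C)C(=O)C(C(=O)C(C)C)=C3O)c(O)c(C(=O)C(C)C)c2O)=C(O)C(C)(C)C1=O | target

Total step count: 10. Longest linear sequence: 9 steps (steps 1 to 8, then step 10); step 9 is a one-step branch.

Steps most likely to fail

Step 8. The C1 carbanion may be protonated before the acyl shift, leaving only the O-aryl ester, or isobutyrate may add at C1 under the steric pressure of the C3 arm. The fallback sets out from 5 and comes back at 15. Bromine–lithium exchange on 5 (n-BuLi, THF, −78 °C) and addition of the aryllithium to isobutyraldehyde gives racemic 1-[3,5-bis(methoxymethyl)-2,4,6-tris(methoxymethoxy)phenyl]-2-methylpropan-1-ol F1. Oxidation with Dess–Martin periodinane gives 1-[3,5-bis(methoxymethyl)-2,4,6-tris(methoxymethoxy)phenyl]-2-methylpropan-1-one F2. Methanolic HCl, as in the first stage of step 10, then removes the three acetals and delivers 15.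

Step 10. Under acid the methylene bridges may cleave and re-form, exchanging ring units into symmetrical by-products; the quinone methide may oligomerise; or bridged phenol and enol may cyclodehydrate. The fallback sets out from 12 and comes back at 16. Methanolic HCl in the presence of excess PhSO2Na removes the acetals and captures each quinone methide at sulfur, giving the bench-stable 1-[2,4,6-trihydroxy-3,5-bis(phenylsulfonylmethyl)phenyl]-2-methylpropan-1-one F3, which is isolated. With 14 and K2CO3 in MeCN at rt, base-induced 1,4-elimination of sulfinate releases the quinone methides one after the other, and the enolate of 14 adds to give 16 without acid.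

Step 5. The arms of the unprotected bromotriol may ionise during concentration, leading to self-condensation or loss of bromine by ipso substitution. The fallback sets out from 5 and comes back at 7. TMSOTf and 2,2'-bipyridyl in CH2Cl2 at 0 °C exchange aryl methoxymethyl ethers directly for aryl trimethylsilyl ethers under non-protic conditions. This gives 7 without passing through the free triol 6; after the bipyridinium salt is removed, 7 enters the lithiation of step 6.

Further compounds
F1 | step 8 | 1-[3,5-bis(methoxymethyl)-2,4,6-tris(methoxymethoxy)phenyl]-2-methylpropan-1-ol (racemic) | CC(C)C(O)c1c(OCOC)c(COC)c(OCOC)c(COC)c1OCOC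
F2 | step 8 | 1-[3,5-bis(methoxymethyl)-2,4,6-tris(methoxymethoxy)phenyl]-2-methylpropan-1-one | CC(C)C(=O)c1c(OCOC)c(COC)c(OCOC)c(COC)c1OCOC
F3 | step 10 | 1-[2,4,6-trihydroxy-3,5-bis(phenylsulfonylmethyl)phenyl]-2-methylpropan-1-one | CC(C)C(=O)c1c(O)c(CS(=O)(=O)c2ccccc2)c(O)c(CS(=O)(=O)c2ccccc2)c1O
F0 | step 5 | none | none
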